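The data were computed on assumed constants; scatter was added.

Millimoles per litre are the unit for the question before us: do we charge the next flask as written, or clean out the impurity first?

| setting | epsilon | flask |
|---|---|---|
| left-handed substrate | 0.50 M | 0.50 M |
| right-handed substrate | 0.50 M | 0.50 M |
| solid reagent | 2 M | 2.00 M |
| racemization catalyst | 25 mM | 25 mM |
| impurity | 44 mM | 29 mM |
| remark | run made earlier |  |
| time |  | 2.0 d |

epsilon run (percent of the left-handed substrate and right-handed substrate together charged)

| time / h | left-handed product / % | right-handed product / % |
|---|---|---|
| 0.417 | 3 | 0 |
| 0.667 | 3 | 2 |
| 1.33 | 1 | 3 |
| 2.50 | 8 | 3 |
| 5.00 | 12 | 8 |

(each reading ± 1.5 percentage points)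

- partner is single-handed; left-handed substrate and right-handed substrate are mirror images of each other, charged as a racemate, each of them at the stated concentration
- as a solid, counted per litre of solution: solid reagent
- what was read earlier has a scatter of 1.5 percentage points, one standard deviation
- at the start none of the solid reagent is in solution
- an excess is below zero if the other one leads
- no earlier run changes the charge of impurity; that part of a forecast is a guess
- the handed part of partner does not stay in what it makes, so the products of the two hands are mirror images too

- left-handed product and right-handed product together, in percent of the left-handed substrate and right-handed substrate charged together, at 2.0 d
- excess of left-handed product over right-handed product in the product at 2.0 d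
- whether the exchange between left-handed substrate and right-handed substrate keeps pace with the reaction: how far the product's excess at 2.0 d gets from its value without exchange to its value with instant exchange (above 80% keeps pace, below 20% hardly takes part, else lags behind)

At 5.00 h the epsilon run reads 12% of left-handed product against 8% of right-handed product, a ratio of 1.50, which is a rough reading of the selectivity factor, each point carrying a scatter of 1.5 percentage points. By that reading the left-handed substrate reacts faster than the right-handed substrate, and the exchange refills it, so we take the rate of exchange to follow the concentration of working racemization catalyst. We suppose that one impurity removes one catalyst for good. For the next flask, 29 mM less 25 mM gives 4.00 mM, and we call this the surplus impurity u, impurity charged minus catalyst charged. On that supposition the impurity, charged in a larger amount than the catalyst, makes the catalyst the limiting reagent of the poisoning, and u is what stays of the impurity once the poisoning is over. If the poisoning is quick beside the reaction, we expect the exchange in this flask to hardly take part and the excess to sink as conversion climbs; this is a guess, since no earlier run changes the charge of impurity. Our decision is to charge the flask as written, since it tests the supposition directly.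

The forecast gives 90% of product, an excess of 14% and an exchange that lags behind, reasoning “if it poisons the catalyst, exchange may be weak”. We part from it on the exchange.

The flask gives 91.7% of product, an excess of 6.87% and an exchange that hardly takes part, 6.5% of the way.

solid reagent ⇌ partner, rate k1*(cs1 - [partner]) while solid is left; crystals form when [partner] > cs1 (solubility = 0.400 M, k = 5.50 × 10⁻⁴ /s); left-handed substrate + racemization catalyst ⇌ right-handed substrate + racemization catalyst, rate k2*[racemization catalyst]*[left-handed substrate] forward; the back reaction follows from the equilibrium constant (k = 7.90 × 10⁻⁴ /M/s); partner + right-handed substrate → right-handed product (k = 3.00 × 10⁻⁵ /M/s); racemization catalyst + impurity → spent catalyst (k = 0.00770 /M/s); partner + left-handed substrate → left-handed product (k = 5.10 × 10⁻⁵ /M/s) While racemization catalyst fell to 16.4% of its charge at 0.200 d, exchange and both product-forming steps ran together in the flask, with left-handed product at 12.9% against 8.03%. After that the flask's substrates went on to product, with partner at 0.392 M at 1.00 d, and by 2.00 d impurity stood at 13.9% of its charge, where u gives 13.8%. In a neighbour flask, the same but charged with 0.012 M of impurity, catalyst stands 13.0 mM above impurity, 52.0% of its charge, and 52.0% remained at 2.00 d, with an excess of 15.9%.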